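Each flask starts with G at 0.070 M and X at 2.00 equiv; beta, gamma and theta differ in J, from 2.00 equiv to 8.00 equiv. G and X make Q and D; D may pair with J to L or with X to E, and two J may go to Z.

common to all: G 0.070 M
- Wednesday's: X 2 equiv; J 1.7 equiv; run made earlier
- Saturday's: X 2 equiv; J 5.2 equiv; run made earlier
- beta: X 2.00 equiv; J 2.00 equiv; time 12 h
- gamma: X 2.00 equiv; J 4.00 equiv; time 12 h
- theta: X 2.00 equiv; J 8.00 equiv; time 12 h

| run | time / h | G / % | Q / % |
|---|---|---|---|
| Wednesday's | 1.00 | 93.4 | 7.1 |
| Wednesday's | 1.50 | 92.0 | 7.9 |
| Wednesday's | 2.50 | 87.3 | 12.0 |
| Wednesday's | 4.00 | 82.5 | 20.7 |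
| Wednesday's | 8.00 | 66.9 | 34.5 |
| Wednesday's | 12.0 | 59.0 | 40.9 |
| Saturday's | 1.00 | 95.2 | 6.1 |
| Saturday's | 1.50 | 91.0 | 9.1 |
| Saturday's | 2.50 | 86.2 | 12.5 |
| Saturday's | 4.00 | 80.8 | 22.0 |
| Saturday's | 8.00 | 65.9 | 33.6 |
| Saturday's | 12.0 | 55.9 | 43.1 |

(readings scatter by 1 percentage point)

- part of the G that has reacted at the end, beta
- part of the G that has reacted at the end, gamma
- part of the G that has reacted at the end, theta
- what raising the equivalents of J from its lowest to its highest value here does to the part of the G that has reacted (changes below 5 percentage points count as none) (no change / it falls / it rises)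

- steps that have been proposed: D + J <-> L; X + D <-> E; G + X -> D + Q; 2 J -> Z

My zero of the scale is a flask on which J has no effect, so both earlier runs should share one curve. With G and X going one for one and X at twofold, the logarithm of [X]/[G], counted from its start, grows steadily with time. Wednesday's 59.0% of G and Saturday's 55.9% at 12.0 h read, on average, 0.0263 /h for this growth, which I call the pace, the second-order rate constant times [G] at the start.

Over 12 h the logarithm reaches 0.315, so 42.6% of G has reacted on my zero, in all three flasks.

The end readings of G in the two runs differ by 3.1 percentage points, and a straight line drawn through them gives 5.3 points from beta to theta, more than the 5 points that counts as a change.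

But this weak link is one pair of readings, each with a scatter of 1 point. All the paired G readings together average a gap of 1 point, and the same line then gives 1.7 points, less than that margin. So I commit to 42.6% and no change.

The forecast says 42%, 43% and 44%, with no change, and its ground is: “There is no clear sign of slowing from D tying up X”.

The flasks give 42.9%, 43.4% and 43.9%: no change, a change of 1 point.

    D + J ⇌ L, settled at all times (K = 300 /M)
    X + D ⇌ E, settled at all times (K = 1800 /M)
    G + X → D + Q (k = 0.00722 /M/min)
    2 J → Z (k = 6.49 × 10⁻⁴ /M/min)

Of the settings tried on gamma, each moved alone by the same factor up or down, the answer responds in this order: X (9.1 points), then time (6.9 points), then G (6.9 points), then J (0.2 points). I put the pace to X: in the neighbour flask, which is theta with 1.20 equiv of X, the logarithm grows at the pace times the equivalents of X less one, which gives 28.1%, and the flask gives 29.4%.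

(The numbers in the tables are calculated on assumed constants, noise included.)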